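Early in both earlier runs the electrophile falls steeply, and then the curves part.

in all of them: electrophile 0.50 mM
- elm: nucleophile 0.37 mM; free base 1 mM; protic impurity 0.25 mM; run made earlier
- cedar: nucleophile 0.83 mM; free base 1 mM; protic impurity 0.25 mM; run made earlier
- flask: nucleophile 0.550 mM; free base 1.00 mM; protic impurity 0.250 mM; time 4.0 min

| run | time / min | electrophile / % | product / % |
|---|---|---|---|
| elm | 0.250 | 61 | 37 |
| elm | 0.667 | 61 | 41 |
| elm | 1.33 | 58 | 44 |
| elm | 2.00 | 56 | 43 |
| elm | 3.00 | 57 | 45 |
| elm | 4.00 | 55 | 41 |
| elm | 5.00 | 54 | 41 |
| cedar | 0.250 | 23 | 77 |
| cedar | 0.667 | 12 | 88 |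
| cedar | 1.33 | 3 | 95 |
| cedar | 2.00 | 4 | 94 |
| cedar | 3.00 | 0 | 100 |
| cedar | 4.00 | 1 | 104 |
| cedar | 5.00 | 4 | 101 |

(readings scatter by 2 percentage points)

- steps under discussion: electrophile + nucleophile <-> acid set free + product; nucleophile + acid set free <-> protonated nucleophile; acid set free + free base <-> salt of the base; nucleophile + protic impurity -> quenched reagent; nucleophile <-> dormant form
- the earlier runs do not show how much of nucleophile is bound; that part of a forecast is a guess

1. part of the electrophile that has reacted at 4.0 min
2. share of free nucleophile in free nucleophile and protonated nucleophile together, at 4.0 min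

Elm flattens by 1.33 min near 43.5% reacted, the mean of its last product and electrophile readings. Cedar reaches full reaction within the scatter. Cedar's nucleophile is more than electrophile and protic impurity together, and elm's is less. The elm level therefore reads as the end of its 0.37 mM of nucleophile, the limiting reagent, shared between two takers, the electrophile and the protic impurity.

If both steps are first order in nucleophile, dividing one rate by the other removes [nucleophile] and time. The fraction of impurity left then equals the fraction of electrophile left raised to a power S. In elm the balance leaves 39.0% of the impurity, so S reads 1.65, the selectivity factor, the rate constant of quenching over that of product formation.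

This reckoning draws the new flask as follows. Quenched reagent per product starts at a slope of 0.825. The knee should come near 1.33 min, since the flask's nucleophile lies between that of elm and that of cedar, and that is earlier than 4.0 min. The asked time therefore lies on the level. There 0.200 mM of electrophile and protic impurity together stays unreacted. Two rounds of substitution in that balance leave 32.4% of the electrophile, so 67.6% has reacted, and the slope has sunk to 0.397.

The forecast says 67%, a little below this reckoning, and a free share of 70%, with the remark “The binding constant is unknown”.

The flask gives 67.7% reacted and a free share of 89.9%.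

    electrophile + nucleophile ⇌ acid set free + product (K = 1.80, k = 370 L mol⁻¹ s⁻¹)
    nucleophile + acid set free ⇌ protonated nucleophile, settled at all times (K = 6.40 × 10⁶ L mol⁻¹)
    acid set free + free base ⇌ salt of the base, settled at all times (K = 2.90 × 10⁷ L mol⁻¹)
    nucleophile + protic impurity → quenched reagent (k = 610 L mol⁻¹ s⁻¹)
    nucleophile ⇌ dormant form (K = 0.950, k = 0.0490 s⁻¹)

The forecast's free share lies 20 percentage points low. At 4.00 min the flask's acid set free stands at 1.76 × 10⁻⁵ mM, which makes 0.113 protonated nucleophile per free nucleophile. With 67.7% reacted, S puts 0.211 mM into quenched reagent.

In the neighbour with 1.2 mM of electrophile, 0.900 mM of electrophile and protic impurity together stays unreacted, and S gives 35.1% reacted. That neighbour gives 35.2%.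

The runs stem from a simulated flask for substances that don't exist; the scatter is artificial.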